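The route cuts both ring A prenyl groups between the benzylic CH2 and the vinylic CH. The C6 chain sits between O5 and O7 and the C8 chain between O7 and O1, so each CH2 can be unmasked as the exocyclic carbon of an ortho-quinone methide. In step 4 an isobutenyl Grignard reagent triggers and intercepts two such species in turn and delivers both linear prenyl groups in one flask. The precursor 5 is phloroglucinol bearing two CH2OH groups and three aryl tert-butyl carbonates. Lithiation of the remaining ring A carbon, addition to a ring B arylacetaldehyde, C2 insertion and acid-induced closure of ring C complete the isoflavone.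

Key step: step 4

Remark on the chemistry: the target has no stereocentre. The carbinol carbons of 16–18 and 26 are racemic and are erased again. The magnesium salts in step 4 are drawn as the free OH compounds. The push–pull C=C of 28 and 29 is drawn without geometry because it equilibrates and vanishes on ring closure.

Step 1
Reactants: 1 phloroglucinol
Product: 2 2,4,6-trihydroxybenzene-1,3-dicarbaldehyde (2,4-diformylphloroglucinol)
Conditions: POCl3 (2.3 equiv), DMF (2.3 equiv), 1,4-dioxane, rt; then ice-water
Reagents that add atoms: N,N-dimethylformamide, CN(C)C=O; water, O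
Why: Vilsmeier–Haack formylation, in which the very electron-rich ring takes up two chloroiminium ions and the two iminium groups then deactivate the last carbon, so hydrolysis should give the 2,4-dialdehyde.

Step 2
Reactants: 2 2,4-diformylphloroglucinol; 3 di-tert-butyl dicarbonate
Product: 4 tri-tert-butyl (2,4-diformylbenzene-1,3,5-triyl) tricarbonate
Conditions: 3 (3.6 equiv), i-Pr2NEt, DMAP (cat.), THF, 0 °C → rt
Reagents that add atoms: di-tert-butyl dicarbonate (3), CC(C)(C)OC(=O)OC(=O)OC(C)(C)C
Why: DMAP-catalysed O-acylation should convert all three phenols, the hydrogen-bonded ones included, into aryl tert-butyl carbonates and leave the aldehydes alone.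

Step 3
Reactants: 4 tris-O-Boc 2,4-diformylphloroglucinol
Product: 5 tri-tert-butyl [2,4-bis(hydroxymethyl)benzene-1,3,5-triyl] tricarbonate
Conditions: BH3·THF, THF, 0 °C; then H2O
Reagents that add atoms: none
Why: Chemoselective borane reduction proceeds through neutral borate esters and not free alkoxides, so both aldehydes are reduced while carbonate migration and early quinone methide formation are avoided.

Step 4
Reactants: 5 tris-O-Boc 2,4-bis(hydroxymethyl)phloroglucinol; 6 2-methylprop-1-enylmagnesium bromide
Product: 10 tert-butyl 3,5-dihydroxy-2,4-bis(3-methylbut-2-enyl)phenyl carbonate (2,4-diprenylphloroglucinol mono-tert-butyl carbonate), via first ortho-quinone methide 7 (not isolated), via monoprenylated benzylic alcohol 8 (not isolated), via second ortho-quinone methide 9 (not isolated)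
Conditions: 6 (5 equiv, 0.5 M in THF), Et2O, 0.05 M, −78 → 0 °C; then aq. NH4Cl
Reagents that add atoms: 2-methylprop-1-enylmagnesium bromide (6), CC(C)=C[Mg]Br
Why: Two equivalents of 6 act as base on the CH2OH groups; each magnesium alkoxide attacks a neighbouring aryl carbonate, the tert-butoxycarbonyl group moves to the benzylic oxygen, and the phenoxide so freed expels tert-butyl carbonate to give an ortho-quinone methide (7, later 9). Two further equivalents add through their vinylic carbon to the exocyclic CH2 in the 1,4 sense, which restores the arene and forms the CH2–CH bond of a linear prenyl group, first in 8 and then in 10. The closest known reaction type is the magnesium-triggered anionic generation of ortho-quinone methides from ortho-(tert-butoxycarbonyloxy)benzyl alcohols with conjugate addition of Grignard reagents, alkenyl ones included; here it is run twice on one ring. No ring is closed and no stereocentre is created. The step needs conjugate instead of carbonyl attack, which the gain of aromaticity secures, and ionisation only at the two benzylic carbons, which is secured because each CH2OH has a carbonate on both ortho oxygens and three carbonates serve two alkoxides, so neither cascade can run out of a migrating group. Since the new bond is made at a carbon that is already fixed to the ring, ether formation, attack through the tertiary allyl terminus and double alkylation of one ring carbon cannot occur, and it is immaterial which flanking carbonate moves because step 5 removes the survivor.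

Step 5
Reactants: 10 2,4-diprenylphloroglucinol mono-tert-butyl carbonate
Product: 12 1,3,5-tris(methoxymethoxy)-2,4-bis(3-methylbut-2-enyl)benzene, via 2,4-diprenylphloroglucinol 11 (not isolated)
Conditions: pyrrolidine, CH2Cl2, rt, Ar; evaporate; NaH, MOMCl, DMF, 0 °C → rt
Reagents that add atoms: chloromethyl methyl ether, COCCl
Why: Aminolysis of the aryl carbonate frees the last phenol without acid, and Williamson-type O-alkylation of the sodium phenoxides with the hard electrophile MOMCl should cap all three oxygens, so the air-sensitive triol 11 need not be isolated.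

Step 6
Reactants: 13 4-hydroxy-2-methoxybenzaldehyde
Product: 14 2-methoxy-4-(methoxymethoxy)benzaldehyde
Conditions: MOMCl, i-Pr2NEt, CH2Cl2, 0 °C → rt
Reagents that add atoms: chloromethyl methyl ether, COCCl
Why: O-alkylation of the single, rather acidic para-formyl phenol with MOMCl under amine base is a routine acetal protection.

Step 7
Reactants: 14 2-methoxy-4-(methoxymethoxy)benzaldehyde; 15 prenyl bromide (1-bromo-3-methylbut-2-ene)
Product: 19 2-methoxy-4-(methoxymethoxy)-3-(3-methylbut-2-enyl)benzaldehyde, via lithium amino alkoxide 16 (not isolated), via C3-lithiated amino alkoxide 17 (not isolated), via prenylated amino alkoxide 18 (not isolated)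
Conditions: N-methylpiperazine, n-BuLi, THF, −20 °C, then 14; n-BuLi, −20 → 0 °C; 15 (excess), −78 °C → rt; aq. NH4Cl
Reagents that add atoms: prenyl bromide (15), CC(C)=CCBr
Why: In situ masking of the aldehyde as an α-amino alkoxide permits directed ortho-lithiation at C3, the carbon activated by both OMe and OMOM; SN2 alkylation with the primary allylic bromide and aqueous collapse of the hemiaminal should then return the aldehyde.

Step 8
Reactants: 19 2-methoxy-4-(methoxymethoxy)-3-prenylbenzaldehyde
Product: 20 1-ethenyl-2-methoxy-4-(methoxymethoxy)-3-(3-methylbut-2-enyl)benzene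
Conditions: Ph3PCH3Br, KOt-Bu, THF, 0 °C → rt
Reagents that add atoms: methyltriphenylphosphonium bromide, C[P+](c1ccccc1)(c1ccccc1)c1ccccc1.[Br-]
Why: Wittig methylenation with the unstabilised ylide is reliable for non-enolisable aryl aldehydes and is compatible with the acetal and the prenyl group.

Step 9
Reactants: 20 ring B styrene
Product: 22 2-[2-methoxy-4-(methoxymethoxy)-3-(3-methylbut-2-enyl)phenyl]ethanol, via B-alkyl-9-BBN adduct 21 (not isolated)
Conditions: 9-BBN (1.1 equiv), THF, 0 °C → rt; then aq. NaOH, H2O2, 0 °C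
Reagents that add atoms: hydrogen peroxide, OO
Why: In this hydroboration–oxidation the bulky borane strongly prefers the monosubstituted vinyl group over the trisubstituted prenyl alkene and places boron on the terminal carbon, and alkaline peroxide does not attack the isolated alkene.

Step 10
Reactants: 22 ring B 2-arylethanol
Product: 23 2-[2-methoxy-4-(methoxymethoxy)-3-(3-methylbut-2-enyl)phenyl]acetaldehyde
Conditions: Dess–Martin periodinane, CH2Cl2, 0 °C → rt; used at once
Reagents that add atoms: none
Why: Dess–Martin oxidation stops at the aldehyde under nearly neutral conditions that spare the alkene, the acetal and the sensitive arylacetaldehyde.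

Step 11
Reactants: 12 1,3,5-tris(methoxymethoxy)-2,4-diprenylbenzene; 23 ring B arylacetaldehyde
Product: 26 2-[2-methoxy-4-(methoxymethoxy)-3-prenylphenyl]-1-[2,4,6-tris(methoxymethoxy)-3,5-diprenylphenyl]ethanol (racemic), via aryllithium 24 (not isolated), via arylcerium dichloride 25 (not isolated)
Conditions: 12, n-BuLi (1.05 equiv), THF, −20 → 0 °C; CeCl3 (anhydrous), −78 °C; 23, −78 °C; aq. NH4Cl
Reagents that add atoms: none
Why: Directed ortho-metalation takes the only ring C–H, which lies between two chelating OMOM groups, and transmetalation gives a weakly basic organocerium reagent whose 1,2-addition should outrun enolisation of 23; the new carbinol centre is racemic and is removed in step 12.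

Step 12
Reactants: 26 diaryl carbinol
Product: 27 2-[2-methoxy-4-(methoxymethoxy)-3-prenylphenyl]-1-[2,4,6-tris(methoxymethoxy)-3,5-diprenylphenyl]ethanone (protected deoxybenzoin)
Conditions: Dess–Martin periodinane, CH2Cl2, 0 °C → rt
Reagents that add atoms: none
Why: Dess–Martin oxidation handles hindered benzylic alcohols and leaves the three trisubstituted alkenes and four acetals untouched.

Step 13
Reactants: 27 protected deoxybenzoin
Product: 28 3-(dimethylamino)-2-[2-methoxy-4-(methoxymethoxy)-3-prenylphenyl]-1-[2,4,6-tris(methoxymethoxy)-3,5-diprenylphenyl]prop-2-en-1-one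
Conditions: t-BuOCH(NMe2)2 (Bredereck's reagent, 3 equiv), toluene, 100 °C
Reagents that add atoms: tert-butoxybis(dimethylamino)methane, CC(C)(C)OC(N(C)C)N(C)C
Why: Aminomethylenation of the doubly activated ArCOCH2Ar methylene with an aminal ester installs the future C2 as an enaminone carbon under neutral to basic conditions, and the more reactive aminal ester is chosen over an amide acetal because the site is hindered.

Step 14
Reactants: 28 protected enaminone
Product: 30 5,7-dihydroxy-3-[4-hydroxy-2-methoxy-3-(3-methylbut-2-enyl)phenyl]-6,8-bis(3-methylbut-2-enyl)chromen-4-one (target), via tetrahydroxy enaminone 29 (not isolated)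
Conditions: 3 M aq. HCl, MeOH, 40 °C, stopped as soon as 29 is consumed
Reagents that add atoms: none
Why: Acid-catalysed acetal methanolysis removes the four MOM groups, and one of the two equivalent ortho phenols of ring A then adds to the enaminone β-carbon and expels dimethylamine (chromone synthesis from ortho-hydroxyaryl enaminones), closing ring C with prenyl groups at C6 and C8.

Compound list
1 | phloroglucinol (benzene-1,3,5-triol) | Oc1cc(O)cc(O)c1 | starting material
2 | 2,4,6-trihydroxybenzene-1,3-dicarbaldehyde | O=Cc1c(O)cc(O)c(C=O)c1O | intermediate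
3 | di-tert-butyl dicarbonate | CC(C)(C)OC(=O)OC(=O)OC(C)(C)C | starting material
4 | tri-tert-butyl (2,4-diformylbenzene-1,3,5-triyl) tricarbonate | O=Cc1c(OC(=O)OC(C)(C)C)cc(OC(=O)OC(C)(C)C)c(C=O)c1OC(=O)OC(C)(C)C | intermediate
5 | tri-tert-butyl [2,4-bis(hydroxymethyl)benzene-1,3,5-triyl] tricarbonate | OCc1c(OC(=O)OC(C)(C)C)cc(OC(=O)OC(C)(C)C)c(CO)c1OC(=O)OC(C)(C)C | intermediate
6 | 2-methylprop-1-enylmagnesium bromide | CC(C)=C[Mg]Br | starting material
7 | 3,5-bis(tert-butoxycarbonyloxy)-4-(hydroxymethyl)-6-methylidenecyclohexa-2,4-dien-1-one | C=C1C(=O)C=C(OC(=O)OC(C)(C)C)C(CO)=C1OC(=O)OC(C)(C)C | intermediate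
8 | di-tert-butyl [5-hydroxy-2-(hydroxymethyl)-4-(3-methylbut-2-enyl)benzene-1,3-diyl] dicarbonate | CC(C)=CCc1c(O)cc(OC(=O)OC(C)(C)C)c(CO)c1OC(=O)OC(C)(C)C | intermediate
9 | 5-(tert-butoxycarbonyloxy)-3-hydroxy-6-methylidene-2-(3-methylbut-2-enyl)cyclohexa-2,4-dien-1-one | C=C1C(=O)C(CC=C(C)C)=C(O)C=C1OC(=O)OC(C)(C)C | intermediate
10 | tert-butyl 3,5-dihydroxy-2,4-bis(3-methylbut-2-enyl)phenyl carbonate | CC(C)=CCc1c(OC(=O)OC(C)(C)C)cc(O)c(CC=C(C)C)c1O | intermediate
11 | 2,4-bis(3-methylbut-2-enyl)benzene-1,3,5-triol | CC(C)=CCc1c(O)cc(O)c(CC=C(C)C)c1O | intermediate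
12 | 1,3,5-tris(methoxymethoxy)-2,4-bis(3-methylbut-2-enyl)benzene | COCOc1cc(OCOC)c(CC=C(C)C)c(OCOC)c1CC=C(C)C | intermediate
13 | 4-hydroxy-2-methoxybenzaldehyde | COc1cc(O)ccc1C=O | starting material
14 | 2-methoxy-4-(methoxymethoxy)benzaldehyde | COCOc1ccc(C=O)c(OC)c1 | intermediate
15 | prenyl bromide (1-bromo-3-methylbut-2-ene) | CC(C)=CCBr | starting material
16 | lithium [2-methoxy-4-(methoxymethoxy)phenyl](4-methylpiperazin-1-yl)methanolate (racemic) | [Li+].[O-]C(N1CCN(C)CC1)c1ccc(OCOC)cc1OC | intermediate
17 | C3-lithio derivative of 16 (racemic) | [Li+].[O-]C(N1CCN(C)CC1)c1ccc(OCOC)c([Li])c1OC | intermediate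
18 | C3-prenyl derivative of 16 (racemic) | [Li+].[O-]C(N1CCN(C)CC1)c1ccc(OCOC)c(CC=C(C)C)c1OC | intermediate
19 | 2-methoxy-4-(methoxymethoxy)-3-(3-methylbut-2-enyl)benzaldehyde | COCOc1ccc(C=O)c(OC)c1CC=C(C)C | intermediate
20 | 1-ethenyl-2-methoxy-4-(methoxymethoxy)-3-(3-methylbut-2-enyl)benzene | COCOc1ccc(C=C)c(OC)c1CC=C(C)C | intermediate
21 | 9-{2-[2-methoxy-4-(methoxymethoxy)-3-(3-methylbut-2-enyl)phenyl]ethyl}-9-borabicyclo[3.3.1]nonane | COCOc1ccc(CCB2C3CCCC2CCC3)c(OC)c1CC=C(C)C | intermediate
22 | 2-[2-methoxy-4-(methoxymethoxy)-3-(3-methylbut-2-enyl)phenyl]ethanol | COCOc1ccc(CCO)c(OC)c1CC=C(C)C | intermediate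
23 | 2-[2-methoxy-4-(methoxymethoxy)-3-(3-methylbut-2-enyl)phenyl]acetaldehyde | COCOc1ccc(CC=O)c(OC)c1CC=C(C)C | intermediate
24 | [2,4,6-tris(methoxymethoxy)-3,5-bis(3-methylbut-2-enyl)phenyl]lithium | [Li]c1c(OCOC)c(CC=C(C)C)c(OCOC)c(CC=C(C)C)c1OCOC | intermediate
25 | [2,4,6-tris(methoxymethoxy)-3,5-bis(3-methylbut-2-enyl)phenyl]cerium dichloride | Cl[Ce](Cl)c1c(OCOC)c(CC=C(C)C)c(OCOC)c(CC=C(C)C)c1OCOC | intermediate
26 | 2-[2-methoxy-4-(methoxymethoxy)-3-prenylphenyl]-1-[2,4,6-tris(methoxymethoxy)-3,5-diprenylphenyl]ethanol (racemic) | COCOc1ccc(CC(O)c2c(OCOC)c(CC=C(C)C)c(OCOC)c(CC=C(C)C)c2OCOC)c(OC)c1CC=C(C)C | intermediate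
27 | 2-[2-methoxy-4-(methoxymethoxy)-3-prenylphenyl]-1-[2,4,6-tris(methoxymethoxy)-3,5-diprenylphenyl]ethanone | COCOc1ccc(CC(=O)c2c(OCOC)c(CC=C(C)C)c(OCOC)c(CC=C(C)C)c2OCOC)c(OC)c1CC=C(C)C | intermediate
28 | 3-(dimethylamino)-2-[2-methoxy-4-(methoxymethoxy)-3-prenylphenyl]-1-[2,4,6-tris(methoxymethoxy)-3,5-diprenylphenyl]prop-2-en-1-one | COCOc1ccc(C(=CN(C)C)C(=O)c2c(OCOC)c(CC=C(C)C)c(OCOC)c(CC=C(C)C)c2OCOC)c(OC)c1CC=C(C)C | intermediate
29 | 3-(dimethylamino)-2-(4-hydroxy-2-methoxy-3-prenylphenyl)-1-(2,4,6-trihydroxy-3,5-diprenylphenyl)prop-2-en-1-one | COc1c(C(=CN(C)C)C(=O)c2c(O)c(CC=C(C)C)c(O)c(CC=C(C)C)c2O)ccc(O)c1CC=C(C)C | intermediate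
30 | 5,7-dihydroxy-3-[4-hydroxy-2-methoxy-3-(3-methylbut-2-enyl)phenyl]-6,8-bis(3-methylbut-2-enyl)chromen-4-one | COc1c(-c2coc3c(CC=C(C)C)c(O)c(CC=C(C)C)c(O)c3c2=O)ccc(O)c1CC=C(C)C | target

Total step count: 14.
Longest linear sequence: 9 steps (1–5, then 11–14). The ring B branch (6–10, then 11–14) is equally long.

Steps most likely to fail

**Step 4.** After the first addition the ring carries a magnesium phenoxide. The second quinone methide is then less electrophilic and may oligomerise or be captured by tert-butoxide before the Grignard reagent adds. Direct attack of excess reagent on a carbonate before it has migrated would also stall the cascade.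
- The fallback gives up the quinone methide logic and installs both chains by iterative directed ortho-metalation. It sets out from 1.
- NaH and MOMCl in DMF give 1,3,5-tris(methoxymethoxy)benzene F1.
- n-BuLi in THF at 0 °C gives [2,4,6-tris(methoxymethoxy)phenyl]lithium F2, which is alkylated with 15 to 1,3,5-tris(methoxymethoxy)-2-(3-methylbut-2-enyl)benzene F3.
- A second lithiation between two OMOM groups gives [2,4,6-tris(methoxymethoxy)-3-(3-methylbut-2-enyl)phenyl]lithium F4.
- A second alkylation with 15 gives 12, where the route is rejoined.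

**Step 11.** Proton transfer from the acidic benzylic α-CH2 of the aldehyde to the hindered aryl-metal species may compete with addition. This would return the arene and let the aldehyde self-condense.
- The fallback replaces carbonyl addition plus oxidation by an acyl cross-coupling with a non-basic arylzinc reagent. It sets out from 22 and 24.
- TEMPO and PhI(OAc)2 in MeCN–H2O oxidise 22 to 2-[2-methoxy-4-(methoxymethoxy)-3-(3-methylbut-2-enyl)phenyl]acetic acid F5.
- Ghosez's reagent (1-chloro-N,N,2-trimethylprop-1-en-1-amine) in CH2Cl2 gives, without acid, 2-[2-methoxy-4-(methoxymethoxy)-3-(3-methylbut-2-enyl)phenyl]acetyl chloride F6.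
- ZnCl2 converts 24 into [2,4,6-tris(methoxymethoxy)-3,5-bis(3-methylbut-2-enyl)phenyl]zinc chloride F7.
- Negishi acylation of F7 with F6 under Pd(PPh3)4 catalysis in THF gives 27, where the route is rejoined. Steps 10 to 12 are not needed.

**Step 14.** Acid-catalysed addition of the freed phenols (or of methanol) to the neighbouring prenyl double bonds may compete with cleavage of the last, most hindered acetal.
- The fallback exchanges the acetals for silyl ethers under buffered aprotic conditions and then liberates the phenols with fluoride. It sets out from 28.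
- TESOTf and 2,2'-bipyridyl in MeCN at 0 °C convert the four aryl MOM ethers into aryl triethylsilyl ethers. The product is 3-(dimethylamino)-2-[2-methoxy-3-prenyl-4-(triethylsilyloxy)phenyl]-1-[3,5-diprenyl-2,4,6-tris(triethylsilyloxy)phenyl]prop-2-en-1-one F8.
- TBAF buffered with AcOH in THF at 0 °C → rt then gives 29, which closes ring C on gentle warming and arrives at 30.

Further compounds
F1 | step 4 | 1,3,5-tris(methoxymethoxy)benzene | COCOc1cc(OCOC)cc(OCOC)c1
F2 | step 4 | [2,4,6-tris(methoxymethoxy)phenyl]lithium | [Li]c1c(OCOC)cc(OCOC)cc1OCOC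
F3 | step 4 | 1,3,5-tris(methoxymethoxy)-2-(3-methylbut-2-enyl)benzene | COCOc1cc(OCOC)c(CC=C(C)C)c(OCOC)c1
F4 | step 4 | [2,4,6-tris(methoxymethoxy)-3-(3-methylbut-2-enyl)phenyl]lithium | [Li]c1c(OCOC)cc(OCOC)c(CC=C(C)C)c1OCOC
F5 | step 11 | 2-[2-methoxy-4-(methoxymethoxy)-3-(3-methylbut-2-enyl)phenyl]acetic acid | COCOc1ccc(CC(=O)O)c(OC)c1CC=C(C)C
F6 | step 11 | 2-[2-methoxy-4-(methoxymethoxy)-3-(3-methylbut-2-enyl)phenyl]acetyl chloride | COCOc1ccc(CC(=O)Cl)c(OC)c1CC=C(C)C
F7 | step 11 | [2,4,6-tris(methoxymethoxy)-3,5-bis(3-methylbut-2-enyl)phenyl]zinc chloride | Cl[Zn]c1c(OCOC)c(CC=C(C)C)c(OCOC)c(CC=C(C)C)c1OCOC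
F8 | step 14 | 3-(dimethylamino)-2-[2-methoxy-3-prenyl-4-(triethylsilyloxy)phenyl]-1-[3,5-diprenyl-2,4,6-tris(triethylsilyloxy)phenyl]prop-2-en-1-one | CC[Si](CC)(CC)Oc1ccc(C(=CN(C)C)C(=O)c2c(O[Si](CC)(CC)CC)c(CC=C(C)C)c(O[Si](CC)(CC)CC)c(CC=C(C)C)c2O[Si](CC)(CC)CC)c(OC)c1CC=C(C)C
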